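The central ring (C1 arylethyl, C2 and C6 benzyl, C3 and C5 OH, C4 H) has its two oxygens 1,3 to each other across C4. It therefore differs by only one molecule of hydrogen from a 4,6-dibenzyl-5-alkylcyclohexane-1,3-dione. That dione is cut at C1–C2 and C3–C4. A benzylmalonate delivers C2 and C3. An acyclic enone bearing the α-benzyl group, the β-arylethyl chain and a methyl ketone terminus delivers C4, C5, C6 and C1. One methoxide-mediated conjugate addition–acylation makes both bonds and the ring, with every substituent already in place. The mirror plane through C1 and C4 makes an ester shift between C2 and C6 harmless. Phenols travel as methyl ethers.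

Key step: step 4

Remark on the chemistry: the target has no stereocentre. All sp3 stereocentres and the alkene geometry created on the way are transient, so racemates, diastereomer mixtures and alkene isomer mixtures are carried forward. The SMILES of such intermediates are written without configuration at sp3 centres.

Step 1
Reactants: 1 diethyl (2-oxopropyl)phosphonate; 2 4-methoxybenzyl chloride
Product: 3 diethyl [1-(4-methoxyphenyl)-3-oxobutan-2-yl]phosphonate (racemic)
Conditions: NaH, NaI (cat.), THF, 0 °C to reflux
Reagents that add atoms: none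
Why: SN2 C-alkylation of the doubly stabilised β-ketophosphonate monoanion at the carbon between P and C=O by a reactive benzylic chloride (iodide catalysis, slight excess of 1 against double alkylation); the new stereocentre is racemic and disappears in step 2.

Step 2
Reactants: 3 diethyl [1-(4-methoxyphenyl)-3-oxobutan-2-yl]phosphonate; 4 3-(4-methoxyphenyl)propanal
Product: 5 (E)-3-(4-methoxybenzyl)-6-(4-methoxyphenyl)hex-3-en-2-one
Conditions: NaH, THF, 0 °C; then 4, 0 °C to 40 °C
Reagents that add atoms: none
Why: Horner–Wadsworth–Emmons olefination in which the fully preformed, weakly basic phosphonate anion should add to the aldehyde rather than enolise it, and phosphate elimination should favour the chain trans to the acetyl group (E); any Z isomer is carried along because step 4 erases the alkene geometry.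

Step 3
Reactants: 6 dimethyl malonate (excess); 2 4-methoxybenzyl chloride
Product: 7 dimethyl 2-(4-methoxybenzyl)malonate
Conditions: NaH, THF/DMF, 0 °C to rt
Reagents that add atoms: none
Why: Malonic ester alkylation (SN2) run in an aprotic medium to avoid the fast methanolysis of 2, with excess 6 suppressing the dibenzylated product.

Step 4
Reactants: 5 (E)-3-(4-methoxybenzyl)-6-(4-methoxyphenyl)hex-3-en-2-one; 7 dimethyl 2-(4-methoxybenzyl)malonate (slight excess)
Product: 9 methyl 1,5-bis(4-methoxybenzyl)-6-[2-(4-methoxyphenyl)ethyl]-2,4-dioxocyclohexane-1-carboxylate (diastereomer mixture), via acyclic Michael adduct 8 (not isolated)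
Conditions: NaOMe (1.2 equiv), MeOH (concentrated), reflux; then cold 1 M HCl
Reagents that add atoms: none
Why: The sodium enolate of 7 adds reversibly to the β-carbon of 5 (C1–C2 bond) and proton transfer gives 8, whose methyl ketone is enolised at C4 and acylated by one of the two geminal esters (C3–C4 bond) with loss of methoxide. The closest known reaction type is the Michael–Claisen annulation by which enones and malonates are routinely converted into cyclohexane-1,3-diones. The single ring closes in the 6-(enolendo)-exo-trig mode, and the methoxide set free at once deprotonates C4 between the two carbonyls, so that the vinylogous carboxylate salt of 9 acts as the thermodynamic sink that drains the crowded and unfavourable addition equilibrium. Of the three new stereocentres, C6 is epimerisable and should settle trans to the C1 chain, while the C1/C2 relationship follows from thermodynamic control of the reversible addition; none needs control, because steps 5 and 6 flatten all three. The selectivity needed is acylation at C4 and not at C6, and ring size secures it, since the C6 enolate could only form a cyclobutanone whose reopening would move the ester from C2 to C6 and, owing to the mirror plane through C1 and C4, lead to the same constitution 9. Methoxide matched to methyl esters rules out ester scrambling, the far higher acidity of 7 keeps 5 from being enolised and self-condensing, and the acidic product can be separated from neutral 5 and 7 by base extraction.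

Step 5
Reactants: 9 methyl 1,5-bis(4-methoxybenzyl)-6-[2-(4-methoxyphenyl)ethyl]-2,4-dioxocyclohexane-1-carboxylate
Product: 11 4,6-bis(4-methoxybenzyl)-5-[2-(4-methoxyphenyl)ethyl]cyclohexane-1,3-dione (diastereomer mixture), via β-keto carboxylate 10 (not isolated)
Conditions: LiCl, H2O, DMSO, 150 °C; then 1 M HCl
Reagents that add atoms: none
Why: Krapcho dealkoxycarbonylation, in which chloride attacks the unhindered O-methyl carbon instead of the neopentyl-like ester carbonyl and the β-keto carboxylate 10 loses CO2 at this temperature, so no hot alkali that could open the dione by retro-Claisen cleavage is needed, the aryl methyl ethers are inert, and the configuration of the new C–H centre is irrelevant.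

Step 6
Reactants: 11 4,6-bis(4-methoxybenzyl)-5-[2-(4-methoxyphenyl)ethyl]cyclohexane-1,3-dione
Product: 12 4,6-bis(4-methoxybenzyl)-5-[2-(4-methoxyphenyl)ethyl]benzene-1,3-diol
Conditions: 10% Pd/C, p-cymene, reflux, N2 sweep
Reagents that add atoms: none
Why: Catalytic dehydrogenative aromatisation of a cyclohexane-1,3-dione to a resorcinol, in which loss of one H2 across C1–C2 (or C1–C6) gives a dienone that tautomerises irreversibly to the arene and erases the three stereocentres, while the anisole rings, the benzylic C–C bonds and the saturated two-carbon bridge are not affected.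

Step 7
Reactants: 12 4,6-bis(4-methoxybenzyl)-5-[2-(4-methoxyphenyl)ethyl]benzene-1,3-diol
Product: 13 4,6-bis(4-hydroxybenzyl)-5-[2-(4-hydroxyphenyl)ethyl]benzene-1,3-diol (target)
Conditions: BBr3 (excess), CH2Cl2, −78 °C to rt; then ice-water
Reagents that add atoms: none
Why: Lewis-acid cleavage of the three aryl methyl ethers with BBr3 (more than one equivalent per oxygen), started and quenched cold so that the acid-sensitive bonds between the resorcinol ring and its 4-hydroxybenzyl groups are not broken by a retro-Friedel–Crafts process.

Compound list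
1 | diethyl (2-oxopropyl)phosphonate | CCOP(=O)(CC(C)=O)OCC | starting material
2 | 4-methoxybenzyl chloride | COc1ccc(CCl)cc1 | starting material
3 | diethyl [1-(4-methoxyphenyl)-3-oxobutan-2-yl]phosphonate (racemic) | CCOP(=O)(OCC)C(Cc1ccc(OC)cc1)C(C)=O | intermediate
4 | 3-(4-methoxyphenyl)propanal | COc1ccc(CCC=O)cc1 | starting material
5 | (E)-3-(4-methoxybenzyl)-6-(4-methoxyphenyl)hex-3-en-2-one | CC(=O)/C(Cc1ccc(OC)cc1)=C/CCc1ccc(OC)cc1 | intermediate
6 | dimethyl malonate | COC(=O)CC(=O)OC | starting material
7 | dimethyl 2-(4-methoxybenzyl)malonate | COC(=O)C(Cc1ccc(OC)cc1)C(=O)OC | intermediate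
8 | dimethyl 2-(4-methoxybenzyl)-2-[4-(4-methoxybenzyl)-1-(4-methoxyphenyl)-5-oxohexan-3-yl]malonate (not isolated) | COC(=O)C(Cc1ccc(OC)cc1)(C(=O)OC)C(CCc1ccc(OC)cc1)C(Cc1ccc(OC)cc1)C(C)=O | intermediate
9 | methyl 1,5-bis(4-methoxybenzyl)-6-[2-(4-methoxyphenyl)ethyl]-2,4-dioxocyclohexane-1-carboxylate (diastereomer mixture) | COC(=O)C1(Cc2ccc(OC)cc2)C(=O)CC(=O)C(Cc2ccc(OC)cc2)C1CCc1ccc(OC)cc1 | intermediate
10 | 1,5-bis(4-methoxybenzyl)-6-[2-(4-methoxyphenyl)ethyl]-2,4-dioxocyclohexane-1-carboxylic acid (formed as its lithium salt, not isolated) | O=C(O)C1(Cc2ccc(OC)cc2)C(=O)CC(=O)C(Cc2ccc(OC)cc2)C1CCc1ccc(OC)cc1 | intermediate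
11 | 4,6-bis(4-methoxybenzyl)-5-[2-(4-methoxyphenyl)ethyl]cyclohexane-1,3-dione (diastereomer mixture) | O=C1CC(=O)C(Cc2ccc(OC)cc2)C(CCc2ccc(OC)cc2)C1Cc1ccc(OC)cc1 | intermediate
12 | 4,6-bis(4-methoxybenzyl)-5-[2-(4-methoxyphenyl)ethyl]benzene-1,3-diol | COc1ccc(CCc2c(Cc3ccc(OC)cc3)c(O)cc(O)c2Cc2ccc(OC)cc2)cc1 | intermediate
13 | 4,6-bis(4-hydroxybenzyl)-5-[2-(4-hydroxyphenyl)ethyl]benzene-1,3-diol | Oc1ccc(CCc2c(Cc3ccc(O)cc3)c(O)cc(O)c2Cc2ccc(O)cc2)cc1 | target

Total step count: 7
Longest linear sequence: 6 steps (1, 2, 4, 5, 6, 7); step 3 is a one-step side branch.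

Steps most likely to fail

**Step 4.**
- **Risk:** A tertiary carbanion has to be joined to the β-carbon of an α,β-disubstituted enone. The addition equilibrium may stay so far on the side of the components that ring closure cannot drain it. The enone would then be slowly lost to deconjugation and self-condensation.
- **Fallback:** It sets out from 5 and 6 and comes back to the route at 9. The much less hindered, unsubstituted malonate 6 is annulated with 5 under NaOMe/MeOH at reflux. This passes through dimethyl 2-[4-(4-methoxybenzyl)-1-(4-methoxyphenyl)-5-oxohexan-3-yl]malonate F1 and gives methyl 5-(4-methoxybenzyl)-6-[2-(4-methoxyphenyl)ethyl]-2,4-dioxocyclohexane-1-carboxylate F2. The second benzyl group is introduced only afterwards. Two equivalents of LiN(iPr)2 (THF, −78 °C to 0 °C) form the dianion. Its more basic, ester-flanked carbon (C2 of the ring numbering) is alkylated by 2 to give 9.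

**Step 6.**
- **Risk:** The fully substituted ring may adsorb slowly on the metal. The hydrogen set free may also be transferred to unreacted dione, which reduces it and removes a ring oxygen.
- **Fallback:** It sets out from 11 and comes back to the route at 13. Catalytic dehydrogenation is replaced by an iodination–elimination sequence. I2 in refluxing MeOH converts the dione through its enol ethers into 1,5-dimethoxy-2,4-bis(4-methoxybenzyl)-3-[2-(4-methoxyphenyl)ethyl]benzene F3. The BBr3 treatment of step 7 then cleaves all five methyl ethers, so the step count does not change.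

**Step 5.**
- **Risk:** Dealkylation of the ester may stay incomplete at a temperature the crowded ring tolerates. A methyl group may also be transferred to carbon C4 of the dione anion that builds up.
- **Fallback:** It sets out from 5 (with 2 used to build a new donor) and comes back to the route at 10, which loses CO2 to give 11. The ester is redesigned for neutral hydrogenolysis. Purchased dibenzyl malonate F4 is alkylated with 2 (NaH, THF/DMF) to give dibenzyl 2-(4-methoxybenzyl)malonate F5. Annulation of F5 with 5 (NaH, THF, reflux) passes through dibenzyl 2-(4-methoxybenzyl)-2-[4-(4-methoxybenzyl)-1-(4-methoxyphenyl)-5-oxohexan-3-yl]malonate F6. It gives benzyl 1,5-bis(4-methoxybenzyl)-6-[2-(4-methoxyphenyl)ethyl]-2,4-dioxocyclohexane-1-carboxylate F7. H2 over Pd/C in EtOAc at rt then frees acid 10, which decarboxylates on gentle warming.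

Further compounds
F1 | step 4 | dimethyl 2-[4-(4-methoxybenzyl)-1-(4-methoxyphenyl)-5-oxohexan-3-yl]malonate | COC(=O)C(C(=O)OC)C(CCc1ccc(OC)cc1)C(Cc1ccc(OC)cc1)C(C)=O
F2 | step 4 | methyl 5-(4-methoxybenzyl)-6-[2-(4-methoxyphenyl)ethyl]-2,4-dioxocyclohexane-1-carboxylate | COC(=O)C1C(=O)CC(=O)C(Cc2ccc(OC)cc2)C1CCc1ccc(OC)cc1
F3 | step 6 | 1,5-dimethoxy-2,4-bis(4-methoxybenzyl)-3-[2-(4-methoxyphenyl)ethyl]benzene | COc1cc(OC)c(Cc2ccc(OC)cc2)c(CCc2ccc(OC)cc2)c1Cc1ccc(OC)cc1
F4 | step 5 | dibenzyl malonate (purchased) | O=C(CC(=O)OCc1ccccc1)OCc1ccccc1
F5 | step 5 | dibenzyl 2-(4-methoxybenzyl)malonate | O=C(OCc1ccccc1)C(Cc1ccc(OC)cc1)C(=O)OCc1ccccc1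
F6 | step 5 | dibenzyl 2-(4-methoxybenzyl)-2-[4-(4-methoxybenzyl)-1-(4-methoxyphenyl)-5-oxohexan-3-yl]malonate | O=C(OCc1ccccc1)C(Cc1ccc(OC)cc1)(C(=O)OCc1ccccc1)C(CCc1ccc(OC)cc1)C(Cc1ccc(OC)cc1)C(C)=O
F7 | step 5 | benzyl 1,5-bis(4-methoxybenzyl)-6-[2-(4-methoxyphenyl)ethyl]-2,4-dioxocyclohexane-1-carboxylate | O=C(OCc1ccccc1)C1(Cc2ccc(OC)cc2)C(=O)CC(=O)C(Cc2ccc(OC)cc2)C1CCc1ccc(OC)cc1
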